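**Plan**

1. Retrosynthesis: cut the acetate C–O, the ring C3–Br bond (from the epimeric alcohol by SN2), the exocyclic C6=CH2 (from a C6 ketone), and then the bond between the ring-bound CH2 and the alkene CH, which gives a cyclopropanol and a (Z)-alkenyl iodide.
2. Enabling feature: ring C6 (the methylidene carbon) is next to C1, which carries the allylic CH2. With C6 as C=O this CH2 is the β (homoenolate) carbon, so C6, C1 and the CH2 are tied into a three-membered ring (a bicyclo[4.1.0]heptan-1-ol) whose strain drives C6–CH2 cleavage and hands the CH2 to palladium.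
3. Forward: a commercial cyclohexenone ketal supplies the six-membered ring; cuprate addition builds CMe2 and a regiodefined enol silane; cyclopropanation adds the temporary ring; the strain-release coupling joins the C5 chain; bromination, methylenation, desilylation and acetylation finish.
4. Stereochemistry: ring C–O (later C–Br by inversion) from CBS reduction; ring CH from cyclopropanation anti to the silyloxy group; chain carbinol from (S)-glyceraldehyde acetonide; Z-alkene from hydroxyl-directed anti-carbomagnesiation, retained in the coupling.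

Key step: step 14

Assumption: compounds 1 and 10 are taken as commercial, and ring locants in the plan follow the target name (C1 = CH bearing the side chain, C3 = CHBr, C6 = C=CH2).

**Route**

Step 1
Reactants: 1 1,4-dioxaspiro[4.5]dec-6-en-8-one
Product: 2 7-iodo-1,4-dioxaspiro[4.5]dec-6-en-8-one
Conditions: I2, pyridine, CH2Cl2, 0 → 25 °C
Reagents that add atoms: iodine, II
Why: Pyridine-mediated α-iodination of an enone (conjugate addition of pyridine, iodination of the enolate, elimination) places iodine only on the α-carbon, and the buffered medium spares the dioxolane.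

Step 2
Reactants: 2 7-iodo-1,4-dioxaspiro[4.5]dec-6-en-8-one
Product: 3 7-methyl-1,4-dioxaspiro[4.5]dec-6-en-8-one
Conditions: MeB(OH)2, Pd(dppf)Cl2 (5 mol %), K2CO3, dioxane/H2O, 80 °C
Reagents that add atoms: methylboronic acid, CB(O)O
Why: Suzuki–Miyaura coupling of an activated α-iodoenone with methylboronic acid exchanges C–I for C–CH3 without touching the ketal.

Step 3
Reactants: 3 7-methyl-1,4-dioxaspiro[4.5]dec-6-en-8-one
Product: 4 (8R)-7-methyl-1,4-dioxaspiro[4.5]dec-6-en-8-ol
Conditions: (S)-2-methyl-CBS-oxazaborolidine (20 mol %), BH3·SMe2, THF, –20 °C; MeOH, then aqueous work-up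
Reagents that add atoms: none
Why: Corey–Bakshi–Shibata reduction of an α-substituted cyclohexenone, with the alkenyl arm as the large group, should deliver hydride to one carbonyl face and set the (R)-carbinol centre (the catalyst enantiomer is the one predicted by the usual model and would be confirmed before scale-up).

Step 4
Reactants: 4 (8R)-7-methyl-1,4-dioxaspiro[4.5]dec-6-en-8-ol
Product: 5 tert-butyldimethyl{[(8R)-7-methyl-1,4-dioxaspiro[4.5]dec-6-en-8-yl]oxy}silane
Conditions: TBSCl, imidazole, DMF, 25 °C
Reagents that add atoms: tert-butyldimethylsilyl chloride, CC(C)(C)[Si](C)(C)Cl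
Why: Standard silylation of the secondary allylic alcohol installs a bulky ether that later shields one ring face and survives the following acidic, organometallic and carbenoid steps.

Step 5
Reactants: 5 tert-butyldimethyl{[(8R)-7-methyl-1,4-dioxaspiro[4.5]dec-6-en-8-yl]oxy}silane
Product: 6 (4R)-4-[(tert-butyldimethylsilyl)oxy]-3-methylcyclohex-2-en-1-one
Conditions: PPTS (cat.), acetone/H2O, 50 °C
Reagents that add atoms: water, O
Why: Mild acid-catalysed hydrolysis of the allylic dioxolane unveils the conjugated enone while the secondary TBS ether is stable to PPTS.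

Step 6
Reactants: 6 (4R)-4-[(tert-butyldimethylsilyl)oxy]-3-methylcyclohex-2-en-1-one
Product: 7 tert-butyl({(1R)-2,2-dimethyl-4-[(trimethylsilyl)oxy]cyclohex-3-en-1-yl}oxy)dimethylsilane
Conditions: Me2CuLi (from MeLi and CuI), TMSCl, THF, –78 → –40 °C; Et3N, cold pH 7 buffer
Reagents that add atoms: lithium dimethylcuprate, [Li+].C[Cu-]C; chlorotrimethylsilane, C[Si](C)(C)Cl
Why: TMSCl-accelerated conjugate addition of the Gilman reagent to the β-methyl enone builds the gem-dimethyl carbon and traps the enolate as the enol silane on the hindered side, a regiochemistry that deprotonation of the ketone would not give; no new stereocentre is formed.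

Step 7
Reactants: 7 tert-butyl({(1R)-2,2-dimethyl-4-[(trimethylsilyl)oxy]cyclohex-3-en-1-yl}oxy)dimethylsilane
Product: 8 (1R,4R,6S)-4-[(tert-butyldimethylsilyl)oxy]-5,5-dimethyl-1-[(trimethylsilyl)oxy]bicyclo[4.1.0]heptane
Conditions: Et2Zn, CH2I2, CH2Cl2, 0 → 25 °C; pyridine, aq. NaHCO3
Reagents that add atoms: diiodomethane, ICI
Why: Simmons–Smith cyclopropanation (Furukawa modification) of the electron-rich enol silane should take place on the face opposite the pseudoaxial C2 methyl of the half-chair with equatorial OTBS, that is anti to the silyloxy group, which sets both ring-fusion carbons of the cis-fused cyclopropane.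

Step 8
Reactants: 8 (1R,4R,6S)-4-[(tert-butyldimethylsilyl)oxy]-5,5-dimethyl-1-[(trimethylsilyl)oxy]bicyclo[4.1.0]heptane
Product: 9 (1R,4R,6S)-5,5-dimethylbicyclo[4.1.0]heptane-1,4-diol
Conditions: TBAF, AcOH, THF, 0 → 25 °C
Reagents that add atoms: none
Why: Acetic acid-buffered fluoride desilylation frees both hydroxyls while avoiding the base-induced ring opening to which free cyclopropanols are prone.

Step 9
Reactants: 10 (4S)-2,2-dimethyl-1,3-dioxolane-4-carbaldehyde
Product: 11 (4R)-4-ethynyl-2,2-dimethyl-1,3-dioxolane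
Conditions: dimethyl (1-diazo-2-oxopropyl)phosphonate, K2CO3, MeOH, 0 → 25 °C
Reagents that add atoms: dimethyl (1-diazo-2-oxopropyl)phosphonate, CC(=O)C(=[N+]=[N-])P(=O)(OC)OC
Why: Seyferth–Gilbert homologation with the Ohira–Bestmann reagent converts the aldehyde into the terminal alkyne under mild carbonate conditions that should preserve the α-alkoxy stereocentre (the descriptor changes only through the priority rules).

Step 10
Reactants: 11 (4R)-4-ethynyl-2,2-dimethyl-1,3-dioxolane
Product: 12 (2R)-but-3-yne-1,2-diol
Conditions: Dowex 50W (H+ form), MeOH, 40 °C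
Reagents that add atoms: none
Why: Acid-catalysed transketalisation with methanol removes the acetonide and exposes the propargylic hydroxyl needed as directing group, with a filtration work-up suited to the water-soluble diol.

Step 11
Reactants: 12 (2R)-but-3-yne-1,2-diol
Product: 14 (2R,3Z)-4-iodo-3-methylbut-3-ene-1,2-diol, via alkenylmagnesium bromide 13 (not isolated)
Conditions: MeMgBr (5 equiv), CuI (20 mol %), THF, –10 → 25 °C; then I2, –78 → 0 °C
Reagents that add atoms: methylmagnesium bromide, C[Mg]Br; iodine, II
Why: Copper-catalysed hydroxyl-directed anti-carbomagnesiation of the propargylic alkoxide adds methyl to the internal alkyne carbon and magnesium to the terminus within a five-membered chelate, so iodinolysis with retention gives the Z-iodide with iodine cis to the carbinol carbon.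

Step 12
Reactants: 14 (2R,3Z)-4-iodo-3-methylbut-3-ene-1,2-diol
Product: 15 (2R,3Z)-1-bromo-4-iodo-3-methylbut-3-en-2-ol
Conditions: CBr4 (1.1 equiv), PPh3 (1.15 equiv), CH2Cl2, –20 → 0 °C
Reagents that add atoms: carbon tetrabromide, BrC(Br)(Br)Br
Why: The Appel reaction at low temperature is selective for the primary hydroxyl over the hindered secondary allylic one and leaves the stereocentre untouched.

Step 13
Reactants: 15 (2R,3Z)-1-bromo-4-iodo-3-methylbut-3-en-2-ol
Product: 16 tert-butyl{[(2R,3Z)-1-bromo-4-iodo-3-methylbut-3-en-2-yl]oxy}dimethylsilane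
Conditions: TBSOTf, 2,6-lutidine, CH2Cl2, –78 → 0 °C
Reagents that add atoms: tert-butyldimethylsilyl trifluoromethanesulfonate, CC(C)(C)[Si](C)(C)OS(=O)(=O)C(F)(F)F
Why: Silylation with the triflate and a weak hindered base protects the bromohydrin without closing it to an epoxide, and an allylic silyl ether, unlike an acetate, cannot ionise with palladium in the next step.

Step 14
Reactants: 9 (1R,4R,6S)-5,5-dimethylbicyclo[4.1.0]heptane-1,4-diol; 16 tert-butyl{[(2R,3Z)-1-bromo-4-iodo-3-methylbut-3-en-2-yl]oxy}dimethylsilane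
Product: 17 (2S,4R)-2-{(2Z,4R)-5-bromo-4-[(tert-butyldimethylsilyl)oxy]-3-methylpent-2-en-1-yl}-4-hydroxy-3,3-dimethylcyclohexan-1-one
Conditions: Pd(OAc)2 (5 mol %), XPhos (10 mol %), Cs2CO3, toluene, 60 °C
Reagents that add atoms: none
Why: Zerovalent palladium adds oxidatively into the C(sp2)–I bond of 16, the iodide is exchanged for the cyclopropanolate of 9, strain-driven β-carbon elimination cleaves the C1–C7 bond to give a primary alkylpalladium ketone homoenolate, and reductive elimination forms the CH2–CH= bond. The closest known reaction type is the palladium-catalysed ring-opening cross-coupling of cyclopropanols, as ketone homoenolate equivalents, with sp2 halides. No ring is closed: the three-membered ring is opened and the six-membered ring is kept. No new stereocentre is created, because the CH next to the new carbonyl keeps the configuration of cyclopropane C6 (none of its bonds is touched) and oxidative addition and reductive elimination retain the Z geometry of 16. The step needs cleavage of the CH2–C(OH) bond and not the CH–C(OH) bond, which the preference of palladium for the less substituted carbon and the quaternary centre flanking C6 should secure, and it needs reductive elimination to outrun β-hydride elimination, for which the bulky biarylphosphine and chelation by the ketone are chosen. Reaction at C–I and not at the primary C–Br bond follows from the rates of oxidative addition, and carbonate at 60 °C should be mild enough to avoid epimerisation next to the carbonyl.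

Step 15
Reactants: 17 (2S,4R)-2-{(2Z,4R)-5-bromo-4-[(tert-butyldimethylsilyl)oxy]-3-methylpent-2-en-1-yl}-4-hydroxy-3,3-dimethylcyclohexan-1-one
Product: 18 (2S,4S)-4-bromo-2-{(2Z,4R)-5-bromo-4-[(tert-butyldimethylsilyl)oxy]-3-methylpent-2-en-1-yl}-3,3-dimethylcyclohexan-1-one
Conditions: CBr4, PPh3, toluene, 0 → 60 °C
Reagents that add atoms: carbon tetrabromide, BrC(Br)(Br)Br
Why: In the Appel reaction of the hydroxy ketone, the conformer with equatorial side chain and axial oxyphosphonium lets bromide attack from the equatorial direction, so SN2 inversion (R to S) should give the equatorial bromide cis to the side chain.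

Step 16
Reactants: 18 (2S,4S)-4-bromo-2-{(2Z,4R)-5-bromo-4-[(tert-butyldimethylsilyl)oxy]-3-methylpent-2-en-1-yl}-3,3-dimethylcyclohexan-1-one
Product: 19 tert-butyl({(2R,3Z)-1-bromo-5-[(1R,3S)-3-bromo-2,2-dimethyl-6-methylidenecyclohexyl]-3-methylpent-3-en-2-yl}oxy)dimethylsilane
Conditions: Cp2Ti(μ-Cl)(μ-CH2)AlMe2 (Tebbe reagent), pyridine, THF/toluene, –40 → 0 °C
Reagents that add atoms: Tebbe reagent, C[Al-]1(C)C[Ti]([Cl+]1)(C1C=CC=C1)C1C=CC=C1
Why: Tebbe methylenation transfers CH2 to the hindered, enolisable ketone through a titanium methylidene and an oxatitanacyclobutane under non-basic conditions, so the α-stereocentre, both alkyl bromides and the silyl ether should survive.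

Step 17
Reactants: 19 tert-butyl({(2R,3Z)-1-bromo-5-[(1R,3S)-3-bromo-2,2-dimethyl-6-methylidenecyclohexyl]-3-methylpent-3-en-2-yl}oxy)dimethylsilane
Product: 20 (2R,3Z)-1-bromo-5-[(1R,3S)-3-bromo-2,2-dimethyl-6-methylidenecyclohexyl]-3-methylpent-3-en-2-ol
Conditions: HF·pyridine, pyridine, THF, 0 → 25 °C
Reagents that add atoms: none
Why: Buffered fluoride desilylation under weakly acidic conditions removes the allylic TBS ether without forming an alkoxide that could displace the neighbouring bromide or isomerise the exocyclic alkene.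

Step 18
Reactants: 20 (2R,3Z)-1-bromo-5-[(1R,3S)-3-bromo-2,2-dimethyl-6-methylidenecyclohexyl]-3-methylpent-3-en-2-ol
Product: 21 (2R,3Z)-1-bromo-5-[(1R,3S)-3-bromo-2,2-dimethyl-6-methylidenecyclohexyl]-3-methylpent-3-en-2-yl acetate
Conditions: Ac2O, pyridine, DMAP (cat.), CH2Cl2, 0 °C
Reagents that add atoms: acetic anhydride, CC(=O)OC(C)=O
Why: DMAP-catalysed acylation of the secondary alcohol with acetic anhydride gives the acetate with retention, pyridine being too weak a base to close the bromohydrin.

**Compound list**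

1 | 1,4-dioxaspiro[4.5]dec-6-en-8-one | O=C1C=CC2(CC1)OCCO2 | starting material
2 | 7-iodo-1,4-dioxaspiro[4.5]dec-6-en-8-one | O=C1C(I)=CC2(CC1)OCCO2 | intermediate
3 | 7-methyl-1,4-dioxaspiro[4.5]dec-6-en-8-one | CC1=CC2(CCC1=O)OCCO2 | intermediate
4 | (8R)-7-methyl-1,4-dioxaspiro[4.5]dec-6-en-8-ol | CC1=CC2(CC[C@H]1O)OCCO2 | intermediate
5 | tert-butyldimethyl{[(8R)-7-methyl-1,4-dioxaspiro[4.5]dec-6-en-8-yl]oxy}silane | CC1=CC2(CC[C@H]1O[Si](C)(C)C(C)(C)C)OCCO2 | intermediate
6 | (4R)-4-[(tert-butyldimethylsilyl)oxy]-3-methylcyclohex-2-en-1-one | CC1=CC(=O)CC[C@H]1O[Si](C)(C)C(C)(C)C | intermediate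
7 | tert-butyl({(1R)-2,2-dimethyl-4-[(trimethylsilyl)oxy]cyclohex-3-en-1-yl}oxy)dimethylsilane | C[Si](C)(C)OC1=CC(C)(C)[C@H](O[Si](C)(C)C(C)(C)C)CC1 | intermediate
8 | (1R,4R,6S)-4-[(tert-butyldimethylsilyl)oxy]-5,5-dimethyl-1-[(trimethylsilyl)oxy]bicyclo[4.1.0]heptane | C[Si](C)(C)O[C@@]12CC[C@@H](O[Si](C)(C)C(C)(C)C)C(C)(C)[C@@H]1C2 | intermediate
9 | (1R,4R,6S)-5,5-dimethylbicyclo[4.1.0]heptane-1,4-diol | O[C@@]12CC[C@@H](O)C(C)(C)[C@@H]1C2 | intermediate
10 | (4S)-2,2-dimethyl-1,3-dioxolane-4-carbaldehyde | O=C[C@@H]1COC(C)(C)O1 | starting material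
11 | (4R)-4-ethynyl-2,2-dimethyl-1,3-dioxolane | C#C[C@@H]1COC(C)(C)O1 | intermediate
12 | (2R)-but-3-yne-1,2-diol | C#C[C@@H](O)CO | intermediate
13 | alkenylmagnesium bromide, [(1Z,3R)-3,4-bis(bromomagnesiooxy)-2-methylbut-1-en-1-yl]magnesium bromide | Br[Mg]/C=C(/C)[C@H](CO[Mg]Br)O[Mg]Br | intermediate
14 | (2R,3Z)-4-iodo-3-methylbut-3-ene-1,2-diol | I/C=C(/C)[C@H](CO)O | intermediate
15 | (2R,3Z)-1-bromo-4-iodo-3-methylbut-3-en-2-ol | I/C=C(/C)[C@H](CBr)O | intermediate
16 | tert-butyl{[(2R,3Z)-1-bromo-4-iodo-3-methylbut-3-en-2-yl]oxy}dimethylsilane | I/C=C(/C)[C@H](CBr)O[Si](C)(C)C(C)(C)C | intermediate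
17 | (2S,4R)-2-{(2Z,4R)-5-bromo-4-[(tert-butyldimethylsilyl)oxy]-3-methylpent-2-en-1-yl}-4-hydroxy-3,3-dimethylcyclohexan-1-one | O=C1CC[C@@H](O)C(C)(C)[C@@H]1C/C=C(/C)[C@H](CBr)O[Si](C)(C)C(C)(C)C | intermediate
18 | (2S,4S)-4-bromo-2-{(2Z,4R)-5-bromo-4-[(tert-butyldimethylsilyl)oxy]-3-methylpent-2-en-1-yl}-3,3-dimethylcyclohexan-1-one | O=C1CC[C@H](Br)C(C)(C)[C@@H]1C/C=C(/C)[C@H](CBr)O[Si](C)(C)C(C)(C)C | intermediate
19 | tert-butyl({(2R,3Z)-1-bromo-5-[(1R,3S)-3-bromo-2,2-dimethyl-6-methylidenecyclohexyl]-3-methylpent-3-en-2-yl}oxy)dimethylsilane | C=C1CC[C@H](Br)C(C)(C)[C@@H]1C/C=C(/C)[C@H](CBr)O[Si](C)(C)C(C)(C)C | intermediate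
20 | (2R,3Z)-1-bromo-5-[(1R,3S)-3-bromo-2,2-dimethyl-6-methylidenecyclohexyl]-3-methylpent-3-en-2-ol | C=C1CC[C@H](Br)C(C)(C)[C@@H]1C/C=C(/C)[C@H](CBr)O | intermediate
21 | (2R,3Z)-1-bromo-5-[(1R,3S)-3-bromo-2,2-dimethyl-6-methylidenecyclohexyl]-3-methylpent-3-en-2-yl acetate (CNP0136568.3) | C=C1CC[C@H](Br)C(C)(C)[C@@H]1C/C=C(/C)[C@H](CBr)OC(C)=O | target

**Step count and risks**

Total step count: 18. Longest linear sequence: 13 steps (steps 1–8, then 14–18); the side-chain branch is steps 9–13.

Steps most likely to fail: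

Step 15 (bromination at the neopentyl carbinol). Anti-periplanar E2 loss of the axial oxyphosphonium toward the ring CH2, or methyl migration and ring contraction by ionisation, may outrun bromide attack at a carbon flanked by the quaternary centre. The fallback separates activation from displacement. It sets out from 17, which with Tf2O and pyridine in CH2Cl2 at –30 °C should give the sulfonate (1R,3S)-3-{(2Z,4R)-5-bromo-4-[(tert-butyldimethylsilyl)oxy]-3-methylpent-2-en-1-yl}-2,2-dimethyl-4-oxocyclohexyl trifluoromethanesulfonate F1. Displacement with Bu4NBr in toluene at –20 → 20 °C, an SN2 reaction of a discrete triflate with a soluble bromide under non-acidic conditions, comes back to the route at 18.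

Step 14 (strain-release coupling). β-Hydride elimination from the alkylpalladium homoenolate would give the 2-methylidene ketone and reduced alkene, and the carbonate base may epimerise the centre next to the carbonyl. The fallback uncouples ring opening from C–C bond formation. It sets out from 9, which with NIS in CH2Cl2 at 0 °C should open electrophilically at the cyclopropane CH2 to (2S,4R)-4-hydroxy-2-(iodomethyl)-3,3-dimethylcyclohexan-1-one F2. Zinc insertion (Zn dust, LiCl, THF, 25 °C) would give {[(1S,3R)-3-hydroxy-2,2-dimethyl-6-oxocyclohexyl]methyl}zinc iodide F3, used without isolation. A base-free Negishi coupling of F3 with 16 (Pd(dppf)Cl2, THF, 25 °C) comes back to the route at 17.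

Step 7 (cyclopropanation). Facial selectivity may erode at the temperature the hindered enol silane needs, and ZnI2 may open the silyloxycyclopropane. The fallback changes the carbenoid and the substrate. It sets out from 7, which with MeLi in THF at 0 °C should give, with retention of enolate regiochemistry, lithium (4R)-4-[(tert-butyldimethylsilyl)oxy]-3,3-dimethylcyclohex-1-en-1-olate F4. Cyclopropanation of this enolate with the samarium carbenoid from CH2I2 and SmI2 at –78 °C should give directly (1R,4R,6S)-4-[(tert-butyldimethylsilyl)oxy]-5,5-dimethylbicyclo[4.1.0]heptan-1-ol F5, the low temperature and the bulkier carbenoid favouring attack anti to the silyloxy group. Desilylation with TBAF and AcOH in THF comes back to the route at 9.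

Further compounds
F1 | step 15 | (1R,3S)-3-{(2Z,4R)-5-bromo-4-[(tert-butyldimethylsilyl)oxy]-3-methylpent-2-en-1-yl}-2,2-dimethyl-4-oxocyclohexyl trifluoromethanesulfonate | O=C1CC[C@@H](OS(=O)(=O)C(F)(F)F)C(C)(C)[C@@H]1C/C=C(/C)[C@H](CBr)O[Si](C)(C)C(C)(C)C
F2 | step 14 | (2S,4R)-4-hydroxy-2-(iodomethyl)-3,3-dimethylcyclohexan-1-one | O=C1CC[C@@H](O)C(C)(C)[C@@H]1CI
F3 | step 14 | {[(1S,3R)-3-hydroxy-2,2-dimethyl-6-oxocyclohexyl]methyl}zinc iodide | O=C1CC[C@@H](O)C(C)(C)[C@@H]1C[Zn]I
F4 | step 7 | lithium (4R)-4-[(tert-butyldimethylsilyl)oxy]-3,3-dimethylcyclohex-1-en-1-olate | [Li]OC1=CC(C)(C)[C@H](O[Si](C)(C)C(C)(C)C)CC1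
F5 | step 7 | (1R,4R,6S)-4-[(tert-butyldimethylsilyl)oxy]-5,5-dimethylbicyclo[4.1.0]heptan-1-ol | O[C@@]12CC[C@@H](O[Si](C)(C)C(C)(C)C)C(C)(C)[C@@H]1C2
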